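## Retrosynthetic overview

1. Target ⇒ (MOM removal) ⇒ disconnect the flavanone C2–C1' bond: enantioselective Pd(II)/PyOx conjugate arylation of 5,7-dihydroxychromone, which dearomatizes its γ-pyrone ring, sets (2S) and joins the two halves.
2. The aryl donor is a flavone-bearing arylboronic acid ⇒ Miyaura borylation of an aryl chloride ⇒ Suzuki coupling of 8-iodo-5,7-bis(MOM)-acacetin with (5-chloro-2-methoxyphenyl)boronic acid. The biaryl is made before any stereocentre exists.
3. 8-Iodoflavone ⇒ acacetin ⇒ one-step thermal annulation of phloroglucinol with ethyl 4-methoxybenzoylacetate.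
4. Ring order: flavone A ring (phloroglucinol) → flavone C ring (step 1) → biaryl bond (step 4) → flavanone C-ring stereocentre by arylation of a preformed chromone (step 6).

Assumption: the target SMILES defines no configuration for the C8–C3' biaryl axis, so it is treated as rotameric and only C2 is controlled.
Assumption: 5,7-dihydroxychromone and (R)-t-BuPyOx are purchased.

## Route

**Step 1**
Reactants: 1 phloroglucinol; 2 ethyl 3-(4-methoxyphenyl)-3-oxopropanoate
Product: 3 acacetin (5,7-dihydroxy-2-(4-methoxyphenyl)-4H-chromen-4-one)
Conditions: neat, 240 °C, Ar, about 1 h (or microwave, solvent-free), –EtOH, –H2O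
Reagents that add atoms: none (all product atoms come from 1 and 2)
Why: Mentzer-type thermal chromone synthesis; C-acylation of the triphenol by the β-keto ester followed by cyclodehydration gives the flavone directly, and non-acidic thermal conditions favour the chromone over the Pechmann coumarin.

**Step 2**
Reactants: 3 acacetin
Product: 4 5,7-bis(methoxymethoxy)-2-(4-methoxyphenyl)-4H-chromen-4-one
Conditions: NaH (2.5 equiv), MOMCl (2.6 equiv), DMF, 0 °C → rt
Reagents that add atoms: chloromethyl methyl ether, COCCl
Why: Williamson-type O-alkylation (MOM protection); NaH/DMF is needed to alkylate the chelated 5-OH, and blocking it is what steers the next step to C8.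

**Step 3**
Reactants: 4
Product: 5 8-iodo-5,7-bis(methoxymethoxy)-2-(4-methoxyphenyl)-4H-chromen-4-one
Conditions: NIS (1.1 equiv), DMF, rt → 45 °C, dark
Reagents that add atoms: N-iodosuccinimide, O=C1CCC(=O)N1I
Why: Electrophilic aromatic iodination; with the 5-oxygen alkylated, 5,7-dialkoxyflavones react at C8 (para to 5-OR, ortho to 7-OR) rather than at C6, which is flanked by two OMOM groups, and neutral conditions keep the MOM ethers intact.

**Step 4**
Reactants: 5; 6 (5-chloro-2-methoxyphenyl)boronic acid
Product: 7 8-(5-chloro-2-methoxyphenyl)-5,7-bis(methoxymethoxy)-2-(4-methoxyphenyl)-4H-chromen-4-one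
Conditions: Pd(PPh3)4 (5 mol %), K2CO3 (3 equiv), DMF/H2O 9:1, 90 °C
Reagents that add atoms: none (all product atoms come from 5 and 6)
Why: Suzuki–Miyaura coupling; Pd/PPh3 inserts into the C–I bond but not the electron-rich C–Cl bond, so the chloride para to OMe survives as the handle for step 5.

**Step 5**
Reactants: 7
Product: 8 {3-[5,7-bis(methoxymethoxy)-2-(4-methoxyphenyl)-4-oxo-4H-chromen-8-yl]-4-methoxyphenyl}boronic acid
Conditions: XPhos Pd G2 (3 mol %), XPhos (6 mol %), B2(OH)4 (3 equiv), KOAc (3 equiv), EtOH, 80 °C; workup at pH about 6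
Reagents that add atoms: tetrahydroxydiboron, OB(O)B(O)O
Why: Miyaura borylation of an electron-rich aryl chloride with an XPhos–Pd catalyst; tetrahydroxydiboron gives the free boronic acid needed for step 6 without a separate ester hydrolysis, and MOM ethers and the flavone tolerate KOAc/EtOH.

**Step 6 (key step)**
Reactants: 8; 9 5,7-dihydroxy-4H-chromen-4-one (2 equiv)
Product: 10 (2S)-5,7-dihydroxy-2-{3-[5,7-bis(methoxymethoxy)-2-(4-methoxyphenyl)-4-oxo-4H-chromen-8-yl]-4-methoxyphenyl}chroman-4-one
Conditions: Pd(OCOCF3)2 (10 mol %), (R)-t-BuPyOx (12 mol %), NH4PF6 (30 mol %), H2O (5 equiv), ClCH2CH2Cl/CF3CH2OH 4:1, 60 °C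
Reagents that add atoms: none (all product atoms come from 8 and 9)
Why: Pd(II)/PyOx-catalysed asymmetric conjugate (1,4-) addition of an arylboronic acid to a chromone; Ar–Pd(PyOx)+ inserts the chromone C2=C3 on one enantioface (the ligand t-Bu group blocks the other) and protonolysis of the Pd enolate gives the 2-arylchroman-4-one, removing the γ-pyrone's aromatic character. The (R)-ligand is chosen by analogy with cyclic enones, where the (S)-ligand gives the face corresponding to (2R); this is my assignment from recall, so (2S) must be confirmed by CD and the antipodal ligand used if the sense is opposite. The base-free, mildly acidic medium avoids retro-oxa-Michael racemisation, and the flavone's own β,β-disubstituted enone does not react.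

**Step 7**
Reactants: 10
Product: 11 2,3-dihydro-4',4'''-di-O-methylamentoflavone (target, 2S)
Conditions: 3 M aq HCl/MeOH–THF, 45 °C; workup kept at pH ≤ 7
Reagents that add atoms: none
Why: Acid-catalysed acetal (MOM) hydrolysis; aryl methyl ethers are inert, and the C2 stereocentre only racemises through base-mediated ring opening to the chalcone, which acidic conditions and a non-basic workup avoid.

## Compound list

1 | phloroglucinol | Oc1cc(O)cc(O)c1 | starting material
2 | ethyl 3-(4-methoxyphenyl)-3-oxopropanoate | CCOC(=O)CC(=O)c1ccc(OC)cc1 | starting material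
3 | acacetin | COc1ccc(-c2cc(=O)c3c(O)cc(O)cc3o2)cc1 | intermediate
4 | 5,7-bis(MOM)-acacetin | COCOc1cc(OCOC)c2c(=O)cc(-c3ccc(OC)cc3)oc2c1 | intermediate
5 | 8-iodo-5,7-bis(MOM)-acacetin | COCOc1cc(OCOC)c2c(=O)cc(-c3ccc(OC)cc3)oc2c1I | intermediate
6 | (5-chloro-2-methoxyphenyl)boronic acid | COc1ccc(Cl)cc1B(O)O | starting material
7 | 8-(5-chloro-2-methoxyphenyl)-5,7-bis(MOM)-acacetin | COCOc1cc(OCOC)c2c(=O)cc(-c3ccc(OC)cc3)oc2c1-c1cc(Cl)ccc1OC | intermediate
8 | flavone arylboronic acid | COCOc1cc(OCOC)c2c(=O)cc(-c3ccc(OC)cc3)oc2c1-c1cc(B(O)O)ccc1OC | intermediate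
9 | 5,7-dihydroxy-4H-chromen-4-one | O=c1ccoc2cc(O)cc(O)c12 | starting material
10 | (2S)-bis-MOM biflavonoid | COCOc1cc(OCOC)c2c(=O)cc(-c3ccc(OC)cc3)oc2c1-c1cc([C@@H]2CC(=O)c3c(O)cc(O)cc3O2)ccc1OC | intermediate
11 | 2,3-dihydro-4',4'''-di-O-methylamentoflavone (2S) | COc1ccc(-c2cc(=O)c3c(O)cc(O)c(-c4cc([C@@H]5CC(=O)c6c(O)cc(O)cc6O5)ccc4OC)c3o2)cc1 | target

## Summary

Total steps: 7. Longest linear sequence: 7 (1 → 11); steps 6 and 7 can be telescoped in one pot.

Steps most likely to fail:

1. **Step 6.** The electron-rich, unprotected dihydroxychromone may be a sluggish acceptor, boronic acid 8 may protodeboronate, and the ee and facial sense are untested on this substrate pair. Fallback: give up the C2–aryl disconnection. Couple 5 with 5-formyl-2-methoxyphenylboronic acid, run a Claisen–Schmidt condensation with 2-hydroxy-4,6-bis(methoxymethoxy)acetophenone to the chalcone, and close the flavanone by organocatalytic asymmetric oxa-Michael cyclisation (or racemic cyclisation with preparative chiral HPLC).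
2. **Step 3.** C8 versus C6 selectivity may be imperfect, and partial loss of the 5-O-MOM group would redirect iodination to C6. Fallback: fix the regiochemistry before the pyrone exists. Iodinate 2-hydroxy-4,6-bis(methoxymethoxy)acetophenone ortho to the free OH, condense with 4-methoxybenzaldehyde, and oxidatively cyclise the chalcone (I2/DMSO) to 5.
3. **Step 5.** Borylation of a hindered, functionalised aryl chloride may be slow, and the product may homocouple or be hard to purify. Fallback: invert the coupling polarity. Borylate iodide 5 to the 8-Bpin flavone, couple it with 3-bromo-4-methoxyphenyl MIDA boronate, and release boronic acid 8 by mild aqueous hydrolysis just before step 6.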